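**Plan**

1. Ring locants used here: C1 = isopropyl-bearing alkene carbon, C2 = alkene CH, C3/C4 = oxirane CH and C(Me), C5–C7 = CH2, C8 = CH(CH2OH), C9 = ketone, C10–C11 = CH2, C12 = CHMe, C13 = CHOH, C14 = enone carbonyl. Retrosynthetic cuts, in order: the two O–Si bonds, the oxirane oxygen (back to a Z C3=C4 alkene), C14=O (back to a carbinol), the ring bond C14–C1, then C9–C10, C2–C3 and C4–C5.
2. Forward: fragment 1 (C1–C9, a Z-enyne Weinreb amide) and fragment 2 (C10–C14, a primary iodide) are joined at C9–C10 by alkyllithium acylation; the single 14-membered carbocycle then closes at C14–C1, followed by oxidation to the dienone, epoxidation and desilylation.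
3. Enabling feature: the C3=C4 alkene (the later oxirane) is conjugated to the C1≡C2 alkyne, so a nickel catalyst held by that alkene joins the C14 aldehyde carbon to the hindered, isopropyl-bearing C1 and delivers hydrogen syn to C2. This closes the cyclotetradecane ring and sets the E C1=C2 geometry in one event.
4. Stereochemistry: C8 by Evans titanium-enolate hydroxymethylation with (R)-4-benzyloxazolidin-2-one; C12/C13 by Brown (Z)-crotylboration; the Z C3=C4 geometry by syn carbocupration of propyne; C3/C4 by reagent-controlled Shi epoxidation with the L-fructose-derived ketone.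

Key step: step 15

Remark: the C14 carbinol formed in step 15 is carried as a mixture of epimers, since step 16 removes this centre; 2-[(4-methoxybenzyl)oxy]acetaldehyde, (−)-Ipc2BOMe and the L-fructose-derived Shi ketone are taken as purchasable.

**Route**

Step 1
Reactants: 1 5-bromopent-1-ene; 2 propyne
Product: 6 (Z)-1-iodo-2-methylhepta-1,6-diene, via pent-4-enylmagnesium bromide 3 (not isolated), via pent-4-enylcopper 4 (not isolated), via (Z)-2-methylhepta-1,6-dienylcopper 5 (not isolated)
Conditions: Mg, Et2O; CuBr·SMe2, Et2O/Me2S, −45 °C; propyne, −25 °C; I2, THF, −78 → 0 °C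
Reagents that add atoms: iodine, II
Why: Normant carbocupration: the alkylcopper reagent should add syn across propyne with the alkyl group on the internal carbon, and iodinolysis of the alkenylcopper with retention should give the Z iodoalkene (chain cis to iodine), which fixes the later C3=C4 geometry.

Step 2
Reactants: 6 (Z)-1-iodo-2-methylhepta-1,6-diene
Product: 8 (Z)-7-iodo-6-methylhept-6-en-1-ol, via B-alkyl-9-BBN adduct 7 (not isolated)
Conditions: 9-BBN, THF, 0 °C → rt; NaOH, H2O2, 0 °C
Reagents that add atoms: hydrogen peroxide, OO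
Why: Brown hydroboration–oxidation: 9-BBN should add only to the monosubstituted alkene with boron at the terminal carbon, the trisubstituted iodoalkene being far less reactive, and alkaline peroxide then gives the primary alcohol.

Step 3
Reactants: 8 (Z)-7-iodo-6-methylhept-6-en-1-ol
Product: 9 (Z)-7-iodo-6-methylhept-6-enoic acid
Conditions: TEMPO (cat.), PhI(OAc)2, MeCN/H2O, rt
Reagents that add atoms: water, O
Why: TEMPO-catalysed oxidation with PhI(OAc)2 in aqueous acetonitrile should carry the primary alcohol through the aldehyde hydrate to the acid without touching the iodoalkene.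

Step 4
Reactants: 9 (Z)-7-iodo-6-methylhept-6-enoic acid; 10 (R)-4-benzyloxazolidin-2-one
Product: 12 (R)-4-benzyl-3-[(Z)-7-iodo-6-methylhept-6-enoyl]oxazolidin-2-one, via mixed pivalic anhydride 11 (not isolated)
Conditions: PivCl, Et3N, THF, −20 °C; then 10, LiCl, rt
Reagents that add atoms: none
Why: N-Acylation of the Evans oxazolidinone through the mixed pivalic anhydride (LiCl/Et3N activation) is a mild, standard way to attach the auxiliary.

Step 5
Reactants: 12 (R)-4-benzyl-3-[(Z)-7-iodo-6-methylhept-6-enoyl]oxazolidin-2-one; 13 1,3,5-trioxane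
Product: 15 (R)-4-benzyl-3-[(2S,6Z)-2-(hydroxymethyl)-7-iodo-6-methylhept-6-enoyl]oxazolidin-2-one, via trichlorotitanium Z-enolate 14 (not isolated)
Conditions: TiCl4, i-Pr2NEt, CH2Cl2, 0 °C; then 13, TiCl4, 0 °C; aq. NH4Cl
Reagents that add atoms: none
Why: Evans asymmetric hydroxymethylation: formaldehyde released from trioxane by TiCl4 should attack the chelated Z titanium enolate on the face opposite the benzyl group, which with the (R)-auxiliary sets C8 as S (aldol-type addition).

Step 6
Reactants: 15 (R)-4-benzyl-3-[(2S,6Z)-2-(hydroxymethyl)-7-iodo-6-methylhept-6-enoyl]oxazolidin-2-one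
Product: 16 (2S,6Z)-2-(hydroxymethyl)-7-iodo-N-methoxy-N,6-dimethylhept-6-enamide
Conditions: MeONHMe·HCl, AlMe3, THF/CH2Cl2, −10 → 0 °C; aq. potassium sodium tartrate
Reagents that add atoms: N,O-dimethylhydroxylamine hydrochloride, CNOC.Cl
Why: Weinreb transamination: the aluminium amide formed from AlMe3 and MeONHMe·HCl, assisted by the free β-hydroxyl, should cleave the exocyclic imide carbonyl and release the auxiliary without epimerization at C8.

Step 7
Reactants: 16 (2S,6Z)-2-(hydroxymethyl)-7-iodo-N-methoxy-N,6-dimethylhept-6-enamide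
Product: 17 (2S,6Z)-2-{[(tert-butyldimethylsilyl)oxy]methyl}-7-iodo-N-methoxy-N,6-dimethylhept-6-enamide
Conditions: TBSCl, imidazole, CH2Cl2, 0 °C → rt
Reagents that add atoms: tert-butyldimethylsilyl chloride, CC(C)(C)[Si](C)(C)Cl
Why: Silylation of the primary alcohol (silyl ether protection) masks the hydroxymethyl group against the organolithium, oxidation and nickel steps that follow.

Step 8
Reactants: 17 (2S,6Z)-2-{[(tert-butyldimethylsilyl)oxy]methyl}-7-iodo-N-methoxy-N,6-dimethylhept-6-enamide; 18 3-methylbut-1-yne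
Product: 19 (2S,6Z)-2-{[(tert-butyldimethylsilyl)oxy]methyl}-N-methoxy-N,6,10-trimethylundec-6-en-8-ynamide (fragment 1)
Conditions: Pd(PPh3)4 (cat.), CuI (cat.), i-Pr2NH, THF, rt, sealed vessel
Reagents that add atoms: none
Why: Sonogashira coupling of the alkenyl iodide with the terminal alkyne should proceed with retention of the Z geometry and tolerate the Weinreb amide and silyl ether, giving the 1,3-enyne that later directs the nickel catalyst.

Step 9
Reactants: 20 2-[(4-methoxybenzyl)oxy]acetaldehyde; 21 cis-but-2-ene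
Product: 25 (2S,3R)-1-[(4-methoxybenzyl)oxy]-3-methylpent-4-en-2-ol, via (Z)-crotylpotassium 22 (not isolated), via (Z)-crotyldiisopinocampheylborane 23 (not isolated), via homoallyl diisopinocampheylborinate 24 (not isolated)
Conditions: 21, KOt-Bu, n-BuLi, THF, −78 → −45 °C; (−)-Ipc2BOMe, −78 °C; BF3·OEt2; 20, −78 °C; NaOH, H2O2
Reagents that add atoms: none
Why: Brown asymmetric crotylboration: the (Z)-crotylborane bearing isopinocampheyl groups derived from (+)-α-pinene should add through a chair transition state to the si face of the aldehyde, the Z geometry giving the syn relationship and the reagent setting C13 as S and C12 as R.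

Step 10
Reactants: 25 (2S,3R)-1-[(4-methoxybenzyl)oxy]-3-methylpent-4-en-2-ol
Product: 26 tert-butyl({(2S,3R)-1-[(4-methoxybenzyl)oxy]-3-methylpent-4-en-2-yl}oxy)dimethylsilane
Conditions: TBSOTf, 2,6-lutidine, CH2Cl2, −78 → 0 °C
Reagents that add atoms: tert-butyldimethylsilyl triflate, CC(C)(C)[Si](C)(C)OS(=O)(=O)C(F)(F)F
Why: Silylation of the secondary alcohol with the reactive silyl triflate (silyl ether protection) should proceed without disturbing the 4-methoxybenzyl ether.

Step 11
Reactants: 26 tert-butyl({(2S,3R)-1-[(4-methoxybenzyl)oxy]-3-methylpent-4-en-2-yl}oxy)dimethylsilane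
Product: 28 tert-butyl({(2S,3R)-5-iodo-1-[(4-methoxybenzyl)oxy]-3-methylpentan-2-yl}oxy)dimethylsilane (fragment 2), via alkylzirconocene chloride 27 (not isolated)
Conditions: Cp2Zr(H)Cl, THF, rt; I2, 0 °C
Reagents that add atoms: iodine, II
Why: Schwartz hydrozirconation places zirconium at the terminal carbon of the monosubstituted alkene and iodinolysis of the C–Zr bond should give the primary iodide in one flask (hydrozirconation–iodination).

Step 12
Reactants: 28 tert-butyl({(2S,3R)-5-iodo-1-[(4-methoxybenzyl)oxy]-3-methylpentan-2-yl}oxy)dimethylsilane; 19 (2S,6Z)-2-{[(tert-butyldimethylsilyl)oxy]methyl}-N-methoxy-N,6,10-trimethylundec-6-en-8-ynamide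
Product: 30 (2S,3R,7S,11Z)-2-[(tert-butyldimethylsilyl)oxy]-7-{[(tert-butyldimethylsilyl)oxy]methyl}-1-[(4-methoxybenzyl)oxy]-3,11,15-trimethylhexadec-11-en-13-yn-6-one, via primary alkyllithium 29 (not isolated)
Conditions: t-BuLi (2 equiv), Et2O/pentane, −78 °C; then 19, −78 → −40 °C; aq. NH4Cl
Reagents that add atoms: none
Why: Iodine–lithium exchange with t-BuLi gives the primary alkyllithium, whose addition to the Weinreb amide stops at the chelated tetrahedral adduct so that work-up should release the C9 ketone without over-addition or loss of the C8 configuration (Weinreb ketone synthesis).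

Step 13
Reactants: 30 (2S,3R,7S,11Z)-2-[(tert-butyldimethylsilyl)oxy]-7-{[(tert-butyldimethylsilyl)oxy]methyl}-1-[(4-methoxybenzyl)oxy]-3,11,15-trimethylhexadec-11-en-13-yn-6-one
Product: 31 (2S,3R,7S,11Z)-2-[(tert-butyldimethylsilyl)oxy]-7-{[(tert-butyldimethylsilyl)oxy]methyl}-1-hydroxy-3,11,15-trimethylhexadec-11-en-13-yn-6-one
Conditions: DDQ, CH2Cl2/pH 7 phosphate buffer, 0 °C
Reagents that add atoms: none
Why: Oxidative cleavage of the 4-methoxybenzyl ether with DDQ in buffered wet dichloromethane should free the C14 alcohol while silyl ethers, ketone and enyne remain.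

Step 14
Reactants: 31 (2S,3R,7S,11Z)-2-[(tert-butyldimethylsilyl)oxy]-7-{[(tert-butyldimethylsilyl)oxy]methyl}-1-hydroxy-3,11,15-trimethylhexadec-11-en-13-yn-6-one
Product: 32 (2S,3R,7S,11Z)-2-[(tert-butyldimethylsilyl)oxy]-7-{[(tert-butyldimethylsilyl)oxy]methyl}-3,11,15-trimethyl-6-oxohexadec-11-en-13-ynal
Conditions: Dess–Martin periodinane, NaHCO3, CH2Cl2, 0 °C → rt
Reagents that add atoms: none
Why: Dess–Martin oxidation under bicarbonate buffering should give the α-silyloxy aldehyde without epimerization at C13.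

Step 15
Reactants: 32 (2S,3R,7S,11Z)-2-[(tert-butyldimethylsilyl)oxy]-7-{[(tert-butyldimethylsilyl)oxy]methyl}-3,11,15-trimethyl-6-oxohexadec-11-en-13-ynal
Product: 33 (1E,3Z,8S,12R,13S)-13-[(tert-butyldimethylsilyl)oxy]-8-{[(tert-butyldimethylsilyl)oxy]methyl}-14-hydroxy-1-isopropyl-4,12-dimethylcyclotetradeca-1,3-dien-9-one (ring locants of the plan; both C14 epimers)
Conditions: Ni(cod)2 (cat.), PCyp3 (tricyclopentylphosphine), Et3B, EtOAc, rt, syringe-pump addition of 32 (high dilution)
Reagents that add atoms: none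
Why: Zerovalent nickel binds the C1≡C2 alkyne together with the conjugated C3=C4 alkene and the C14 aldehyde, oxidative cyclization should give an oxanickelacyclopentene with the new C14–C1 bond and nickel on C2, and ethyl transfer from Et3B, β-hydride elimination (loss of ethene) and C–H reductive elimination then deliver hydrogen to C2 syn to C14. The closest known reaction type is the nickel-catalysed reductive coupling of alkynes with aldehydes, in its alkene-directed 1,3-enyne form and in its ynal macrocyclization form. The single ring closes in the 14-endo-dig mode, both alkyne carbons ending inside the cyclotetradecadiene. The only new stereocentre, the C14 carbinol, is expected to form mainly anti to the C13 silyloxy group (Felkin sense) but needs no control because step 16 oxidizes it, while the C1=C2 geometry (C14 and H cis, hence isopropyl cis to C3) is fixed by the syn addition. The step needs regioselectivity for C1 over C2, which the coordinated C3=C4 alkene should secure by holding nickel next to C2; chemoselectivity for the aldehyde over the C9 ketone, which the much lower reactivity of ketones in this coupling should secure; and ring closure over oligomerization, which slow addition at high dilution should secure.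

Step 16
Reactants: 33 (1E,3Z,8S,12R,13S)-13-[(tert-butyldimethylsilyl)oxy]-8-{[(tert-butyldimethylsilyl)oxy]methyl}-14-hydroxy-1-isopropyl-4,12-dimethylcyclotetradeca-1,3-dien-9-one
Product: 34 (1E,3Z,8S,12R,13S)-13-[(tert-butyldimethylsilyl)oxy]-8-{[(tert-butyldimethylsilyl)oxy]methyl}-1-isopropyl-4,12-dimethylcyclotetradeca-1,3-diene-9,14-dione (ring locants of the plan)
Conditions: Dess–Martin periodinane, NaHCO3, CH2Cl2, 0 °C → rt
Reagents that add atoms: none
Why: Dess–Martin oxidation of the dienylic alcohol should give the conjugated dienone and removes the uncontrolled C14 stereocentre.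

Step 17
Reactants: 34 (1E,3Z,8S,12R,13S)-13-[(tert-butyldimethylsilyl)oxy]-8-{[(tert-butyldimethylsilyl)oxy]methyl}-1-isopropyl-4,12-dimethylcyclotetradeca-1,3-diene-9,14-dione
Product: 35 (1E,3S,4R,8S,12R,13S)-13-[(tert-butyldimethylsilyl)oxy]-8-{[(tert-butyldimethylsilyl)oxy]methyl}-3,4-epoxy-1-isopropyl-4,12-dimethylcyclotetradec-1-ene-9,14-dione (ring locants of the plan)
Conditions: L-fructose-derived Shi ketone (cat.), Oxone (2KHSO5·KHSO4·K2SO4), K2CO3, Bu4NHSO4, MeCN/CH2(OMe)2/aq. Na2B4O7–Na2EDTA buffer, 0 °C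
Reagents that add atoms: potassium peroxymonosulfate, [K+].[O-]S(=O)(=O)OO
Why: Shi asymmetric epoxidation: the chiral dioxirane from the L-fructose-derived ketone should transfer oxygen only to the electron-richer γ,δ alkene (C3=C4) of the dienone through the spiro transition state that places the C3 hydrogen toward the catalyst's dioxolane, syn delivery to the Z alkene giving the cis (3S,4R) oxirane under reagent control.

Step 18
Reactants: 35 (1E,3S,4R,8S,12R,13S)-13-[(tert-butyldimethylsilyl)oxy]-8-{[(tert-butyldimethylsilyl)oxy]methyl}-3,4-epoxy-1-isopropyl-4,12-dimethylcyclotetradec-1-ene-9,14-dione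
Product: 36 (1E,3S,4R,8S,12R,13S)-3,4-epoxy-13-hydroxy-8-(hydroxymethyl)-1-isopropyl-4,12-dimethylcyclotetradec-1-ene-9,14-dione (CNP0110598.2)
Conditions: HF·pyridine, pyridine, THF, 0 °C → rt
Reagents that add atoms: none
Why: Desilylation with pyridine-buffered HF·pyridine (fluoride-mediated silyl ether cleavage) should remove both silyl groups under conditions mild enough for the vinyl epoxide, the α-ketol and the β-hydroxy ketone.

**Compound list**

1 | 5-bromopent-1-ene | C=CCCCBr | starting material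
2 | propyne | CC#C | starting material
3 | pent-4-enylmagnesium bromide | C=CCCC[Mg]Br | intermediate
4 | pent-4-enylcopper (MgBr2·SMe2 complex) | C=CCCC[Cu] | intermediate
5 | (Z)-2-methylhepta-1,6-dienylcopper | C=CCCC/C(C)=C\[Cu] | intermediate
6 | (Z)-1-iodo-2-methylhepta-1,6-diene | C=CCCC/C(C)=C\I | intermediate
7 | 9-[(Z)-7-iodo-6-methylhept-6-en-1-yl]-9-borabicyclo[3.3.1]nonane | I/C=C(C)\CCCCCB1C2CCCC1CCC2 | intermediate
8 | (Z)-7-iodo-6-methylhept-6-en-1-ol | OCCCCC/C(C)=C\I | intermediate
9 | (Z)-7-iodo-6-methylhept-6-enoic acid | OC(=O)CCCC/C(C)=C\I | intermediate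
10 | (R)-4-benzyloxazolidin-2-one | O=C1N[C@H](Cc2ccccc2)CO1 | starting material
11 | (Z)-7-iodo-6-methylhept-6-enoic pivalic anhydride | CC(C)(C)C(=O)OC(=O)CCCC/C(C)=C\I | intermediate
12 | (R)-4-benzyl-3-[(Z)-7-iodo-6-methylhept-6-enoyl]oxazolidin-2-one | O=C(CCCC/C(C)=C\I)N1[C@H](Cc2ccccc2)COC1=O | intermediate
13 | 1,3,5-trioxane | C1OCOCO1 | starting material
14 | trichlorotitanium Z-enolate of 12 | Cl[Ti](Cl)(Cl)O/C(=C\CCC/C(C)=C\I)N1[C@H](Cc2ccccc2)COC1=O | intermediate
15 | (R)-4-benzyl-3-[(2S,6Z)-2-(hydroxymethyl)-7-iodo-6-methylhept-6-enoyl]oxazolidin-2-one | O=C([C@H](CO)CCC/C(C)=C\I)N1[C@H](Cc2ccccc2)COC1=O | intermediate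
16 | (2S,6Z)-2-(hydroxymethyl)-7-iodo-N-methoxy-N,6-dimethylhept-6-enamide | CON(C)C(=O)[C@H](CO)CCC/C(C)=C\I | intermediate
17 | (2S,6Z)-2-{[(tert-butyldimethylsilyl)oxy]methyl}-7-iodo-N-methoxy-N,6-dimethylhept-6-enamide | CON(C)C(=O)[C@H](CO[Si](C)(C)C(C)(C)C)CCC/C(C)=C\I | intermediate
18 | 3-methylbut-1-yne | CC(C)C#C | starting material
19 | (2S,6Z)-2-{[(tert-butyldimethylsilyl)oxy]methyl}-N-methoxy-N,6,10-trimethylundec-6-en-8-ynamide (fragment 1) | CON(C)C(=O)[C@H](CO[Si](C)(C)C(C)(C)C)CCC/C(C)=C\C#CC(C)C | intermediate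
20 | 2-[(4-methoxybenzyl)oxy]acetaldehyde | COc1ccc(COCC=O)cc1 | starting material
21 | cis-but-2-ene | C/C=C\C | starting material
22 | (Z)-but-2-enylpotassium | C/C=C\C[K] | intermediate
23 | (Z)-but-2-enyldiisopinocampheylborane (isopinocampheyl groups from (+)-α-pinene) | C/C=C\CB([C@@H]1C[C@@H]2C[C@H]([C@H]1C)C2(C)C)[C@@H]1C[C@@H]2C[C@H]([C@H]1C)C2(C)C | intermediate
24 | diisopinocampheylborinate of 25 | COc1ccc(COC[C@@H](OB([C@@H]2C[C@@H]3C[C@H]([C@H]2C)C3(C)C)[C@@H]2C[C@@H]3C[C@H]([C@H]2C)C3(C)C)[C@H](C)C=C)cc1 | intermediate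
25 | (2S,3R)-1-[(4-methoxybenzyl)oxy]-3-methylpent-4-en-2-ol | COc1ccc(COC[C@@H](O)[C@H](C)C=C)cc1 | intermediate
26 | tert-butyl({(2S,3R)-1-[(4-methoxybenzyl)oxy]-3-methylpent-4-en-2-yl}oxy)dimethylsilane | COc1ccc(COC[C@@H](O[Si](C)(C)C(C)(C)C)[C@H](C)C=C)cc1 | intermediate
27 | chlorobis(cyclopentadienyl){(3R,4S)-4-[(tert-butyldimethylsilyl)oxy]-5-[(4-methoxybenzyl)oxy]-3-methylpentyl}zirconium | COc1ccc(COC[C@@H](O[Si](C)(C)C(C)(C)C)[C@H](C)CC[Zr](Cl)(C2C=CC=C2)C2C=CC=C2)cc1 | intermediate
28 | tert-butyl({(2S,3R)-5-iodo-1-[(4-methoxybenzyl)oxy]-3-methylpentan-2-yl}oxy)dimethylsilane (fragment 2) | COc1ccc(COC[C@@H](O[Si](C)(C)C(C)(C)C)[C@H](C)CCI)cc1 | intermediate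
29 | {(3R,4S)-4-[(tert-butyldimethylsilyl)oxy]-5-[(4-methoxybenzyl)oxy]-3-methylpentyl}lithium | COc1ccc(COC[C@@H](O[Si](C)(C)C(C)(C)C)[C@H](C)CC[Li])cc1 | intermediate
30 | (2S,3R,7S,11Z)-2-[(tert-butyldimethylsilyl)oxy]-7-{[(tert-butyldimethylsilyl)oxy]methyl}-1-[(4-methoxybenzyl)oxy]-3,11,15-trimethylhexadec-11-en-13-yn-6-one | COc1ccc(COC[C@@H](O[Si](C)(C)C(C)(C)C)[C@H](C)CCC(=O)[C@H](CO[Si](C)(C)C(C)(C)C)CCC/C(C)=C\C#CC(C)C)cc1 | intermediate
31 | (2S,3R,7S,11Z)-2-[(tert-butyldimethylsilyl)oxy]-7-{[(tert-butyldimethylsilyl)oxy]methyl}-1-hydroxy-3,11,15-trimethylhexadec-11-en-13-yn-6-one | OC[C@@H](O[Si](C)(C)C(C)(C)C)[C@H](C)CCC(=O)[C@H](CO[Si](C)(C)C(C)(C)C)CCC/C(C)=C\C#CC(C)C | intermediate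
32 | (2S,3R,7S,11Z)-2-[(tert-butyldimethylsilyl)oxy]-7-{[(tert-butyldimethylsilyl)oxy]methyl}-3,11,15-trimethyl-6-oxohexadec-11-en-13-ynal | O=C[C@@H](O[Si](C)(C)C(C)(C)C)[C@H](C)CCC(=O)[C@H](CO[Si](C)(C)C(C)(C)C)CCC/C(C)=C\C#CC(C)C | intermediate
33 | (1E,3Z,8S,12R,13S)-13-[(tert-butyldimethylsilyl)oxy]-8-{[(tert-butyldimethylsilyl)oxy]methyl}-14-hydroxy-1-isopropyl-4,12-dimethylcyclotetradeca-1,3-dien-9-one (both C14 epimers) | CC(C)/C1=C\C=C(C)/CCC[C@@H](CO[Si](C)(C)C(C)(C)C)C(=O)CC[C@@H](C)[C@H](O[Si](C)(C)C(C)(C)C)C1O | intermediate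
34 | (1E,3Z,8S,12R,13S)-13-[(tert-butyldimethylsilyl)oxy]-8-{[(tert-butyldimethylsilyl)oxy]methyl}-1-isopropyl-4,12-dimethylcyclotetradeca-1,3-diene-9,14-dione | CC(C)/C1=C\C=C(C)/CCC[C@@H](CO[Si](C)(C)C(C)(C)C)C(=O)CC[C@@H](C)[C@H](O[Si](C)(C)C(C)(C)C)C1=O | intermediate
35 | (1E,3S,4R,8S,12R,13S)-13-[(tert-butyldimethylsilyl)oxy]-8-{[(tert-butyldimethylsilyl)oxy]methyl}-3,4-epoxy-1-isopropyl-4,12-dimethylcyclotetradec-1-ene-9,14-dione | CC(C)/C1=C\[C@@H]2O[C@]2(C)CCC[C@@H](CO[Si](C)(C)C(C)(C)C)C(=O)CC[C@@H](C)[C@H](O[Si](C)(C)C(C)(C)C)C1=O | intermediate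
36 | (1E,3S,4R,8S,12R,13S)-3,4-epoxy-13-hydroxy-8-(hydroxymethyl)-1-isopropyl-4,12-dimethylcyclotetradec-1-ene-9,14-dione (CNP0110598.2) | CC(C)/C1=C\[C@@H]2O[C@]2(C)CCC[C@@H](CO)C(=O)CC[C@@H](C)[C@H](O)C1=O | target

**Count and risks**

Total step count: 18 (fragment 1: steps 1–8; fragment 2: steps 9–11; union and endgame: steps 12–18).
Longest linear sequence: 15 steps (steps 1–8, then 12–18).

Steps most likely to fail:

Step 15. Ring strain in the 14-membered transition state may override the alkene's directing effect and close the ring through C2 (13-membered, exocyclic alkene). Intermolecular coupling, oligomerization and simple aldehyde reduction may also outrun the closure. Fallback: the C14–C1 bond would be made between two pieces by the same coupling, and the ring closed at C10–C11 by metathesis. From 26, DDQ cleavage of the 4-methoxybenzyl ether would give (2S,3R)-2-[(tert-butyldimethylsilyl)oxy]-3-methylpent-4-en-1-ol F1, and Dess–Martin oxidation the aldehyde (2S,3R)-2-[(tert-butyldimethylsilyl)oxy]-3-methylpent-4-enal F2. Nickel-catalysed alkene-directed reductive coupling (Ni(cod)2, PCyp3, Et3B) of F2 with enyne 19 should give the dienol Weinreb amide (2S,6Z,8E,11S,12R)-11-[(tert-butyldimethylsilyl)oxy]-2-{[(tert-butyldimethylsilyl)oxy]methyl}-10-hydroxy-N-methoxy-N,6,12-trimethyl-9-(propan-2-yl)tetradeca-6,8,13-trienamide F3. Excess vinylmagnesium bromide would convert the amide into the vinyl ketone (4S,8Z,10E,13S,14R)-13-[(tert-butyldimethylsilyl)oxy]-4-{[(tert-butyldimethylsilyl)oxy]methyl}-12-hydroxy-8,14-dimethyl-11-(propan-2-yl)hexadeca-1,8,10,15-tetraen-3-one F4. Ring-closing metathesis with the second-generation Hoveyda–Grubbs catalyst should give the macrocyclic trienone (1E,3Z,8S,10E,12R,13S)-13-[(tert-butyldimethylsilyl)oxy]-8-{[(tert-butyldimethylsilyl)oxy]methyl}-14-hydroxy-1-isopropyl-4,12-dimethylcyclotetradeca-1,3,10-trien-9-one F5. Conjugate reduction of its C10=C11 enone with Stryker's reagent [(Ph3P)CuH]6 would rejoin the route at 33.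

Step 17. The conformational bias of the 14-membered dienone may oppose the catalyst and lead to poor facial selectivity. Oxygen transfer to the conjugated, electron-poorer diene may be slow, and the basic buffer may epimerize C8. Fallback: oxygen would be delivered to the opposite face in two stages instead of by direct transfer. From 34, NBS in wet THF should give the bromohydrin (1E,3R,4R,8S,12R,13S)-3-bromo-13-[(tert-butyldimethylsilyl)oxy]-8-{[(tert-butyldimethylsilyl)oxy]methyl}-4-hydroxy-1-isopropyl-4,12-dimethylcyclotetradec-1-ene-9,14-dione F6 (bromonium ion on the accessible face, water anti at the tertiary C4). K2CO3 in methanol would then close the oxirane by displacement of bromide with inversion at C3, rejoining the route at 35.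

Step 18. Fluoride or acid may open the vinyl epoxide; the β-hydroxy ketone may undergo retro-aldol loss of formaldehyde or elimination; and the α-ketol may shift during slow removal of the hindered C13 silyl ether. Fallback: the order of the last two operations would be inverted so that no epoxide is present during desilylation. From 34, HF·pyridine would give the diol (1E,3Z,8S,12R,13S)-13-hydroxy-8-(hydroxymethyl)-1-isopropyl-4,12-dimethylcyclotetradeca-1,3-diene-9,14-dione F7. Shi epoxidation of F7 with the same L-fructose-derived ketone, as the last operation, would then give 36 directly.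

**Further compounds**

F1 | step 15 | (2S,3R)-2-[(tert-butyldimethylsilyl)oxy]-3-methylpent-4-en-1-ol | OC[C@@H](O[Si](C)(C)C(C)(C)C)[C@H](C)C=C
F2 | step 15 | (2S,3R)-2-[(tert-butyldimethylsilyl)oxy]-3-methylpent-4-enal | O=C[C@@H](O[Si](C)(C)C(C)(C)C)[C@H](C)C=C
F3 | step 15 | (2S,6Z,8E,11S,12R)-11-[(tert-butyldimethylsilyl)oxy]-2-{[(tert-butyldimethylsilyl)oxy]methyl}-10-hydroxy-N-methoxy-N,6,12-trimethyl-9-(propan-2-yl)tetradeca-6,8,13-trienamide | CON(C)C(=O)[C@H](CO[Si](C)(C)C(C)(C)C)CCC/C(C)=C\C=C(/C(C)C)C(O)[C@@H](O[Si](C)(C)C(C)(C)C)[C@H](C)C=C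
F4 | step 15 | (4S,8Z,10E,13S,14R)-13-[(tert-butyldimethylsilyl)oxy]-4-{[(tert-butyldimethylsilyl)oxy]methyl}-12-hydroxy-8,14-dimethyl-11-(propan-2-yl)hexadeca-1,8,10,15-tetraen-3-one | C=CC(=O)[C@H](CO[Si](C)(C)C(C)(C)C)CCC/C(C)=C\C=C(/C(C)C)C(O)[C@@H](O[Si](C)(C)C(C)(C)C)[C@H](C)C=C
F5 | step 15 | (1E,3Z,8S,10E,12R,13S)-13-[(tert-butyldimethylsilyl)oxy]-8-{[(tert-butyldimethylsilyl)oxy]methyl}-14-hydroxy-1-isopropyl-4,12-dimethylcyclotetradeca-1,3,10-trien-9-one | CC(C)/C1=C\C=C(C)/CCC[C@@H](CO[Si](C)(C)C(C)(C)C)C(=O)/C=C/[C@@H](C)[C@H](O[Si](C)(C)C(C)(C)C)C1O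
F6 | step 17 | (1E,3R,4R,8S,12R,13S)-3-bromo-13-[(tert-butyldimethylsilyl)oxy]-8-{[(tert-butyldimethylsilyl)oxy]methyl}-4-hydroxy-1-isopropyl-4,12-dimethylcyclotetradec-1-ene-9,14-dione | CC(C)/C1=C\[C@@H](Br)[C@@](O)(C)CCC[C@@H](CO[Si](C)(C)C(C)(C)C)C(=O)CC[C@@H](C)[C@H](O[Si](C)(C)C(C)(C)C)C1=O
F7 | step 18 | (1E,3Z,8S,12R,13S)-13-hydroxy-8-(hydroxymethyl)-1-isopropyl-4,12-dimethylcyclotetradeca-1,3-diene-9,14-dione | CC(C)/C1=C\C=C(C)/CCC[C@@H](CO)C(=O)CC[C@@H](C)[C@H](O)C1=O
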